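**Plan**

- Retrosynthesis: remove the five benzyl ethers and a tert-butoxycarbonyl helper on C3; cut the C3–C3' bond between flavanone ring C and flavone ring B, giving a flavanone β-keto ester and a flavone aryl(mesityl)iodonium salt; open the flavanone at O1–C2 and C2–C3 (oxa-Michael, Knoevenagel); open the flavone at O1–C2 (2'-hydroxychalcone).
- Forward: the flavone is built first (chalcone, oxidative cyclisation) and its C3'–Br is turned into SnBu3, then into the iodonium salt. The flavanone ring is made by Knoevenagel/oxa-Michael as a racemic, equilibrating β-keto ester. The halves are joined by C3 arylation, followed by decarboxylation and hydrogenolysis.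
- Enabling feature: flavanone C3 lies between the C4 ketone and, through C2, the ring oxygen O1. Its β-keto ester is therefore a soft C-nucleophile and, by reversible opening of the O1–C2 bond, stereolabile at C2 until C3 becomes quaternary. The bond made is ortho to the C4' oxygen of ring B.
- Stereochemistry: C2 is set by dynamic kinetic resolution in the arylation (chiral Cu–bisoxazoline). C3 is set trans to the C2 aryl by thermodynamic ketonisation after decarboxylation, giving (2S,3R).

Key step: step 8

Assumption: the sense of induction of the bisoxazoline ligand in step 8 cannot be derived from precedent; (S,S)-Ph-BOX is written, and the mirror-image ligand is used if it selects the (2R) enolate.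

**Route**

Step 1
Reactants: 1 2',6'-dihydroxy-4'-methoxyacetophenone
Product: 2 1-[2-(benzyloxy)-6-hydroxy-4-methoxyphenyl]ethan-1-one
Conditions: BnBr (1.05 equiv), K2CO3 (1.2 equiv), acetone, reflux
Reagents that add atoms: benzyl bromide, BrCc1ccccc1
Why: Williamson etherification; after the first alkylation the remaining OH is held in the hydrogen bond to the acetyl C=O and is much less nucleophilic, so the mono-ether should result.

Step 2
Reactants: 2 1-[2-(benzyloxy)-6-hydroxy-4-methoxyphenyl]ethan-1-one; 3 4-(benzyloxy)-3-bromobenzaldehyde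
Product: 4 (E)-1-[2-(benzyloxy)-6-hydroxy-4-methoxyphenyl]-3-[4-(benzyloxy)-3-bromophenyl]prop-2-en-1-one
Conditions: KOH (aq. 50 %), EtOH/THF, rt
Reagents that add atoms: none
Why: Claisen–Schmidt aldol condensation of the methyl ketone enolate with a non-enolisable aldehyde should give the E-chalcone, and the aryl bromide and benzyl ethers are inert to aqueous base at room temperature.

Step 3
Reactants: 4 the 2'-hydroxychalcone
Product: 5 5-(benzyloxy)-2-[4-(benzyloxy)-3-bromophenyl]-7-methoxy-4H-chromen-4-one
Conditions: I2 (10 mol %), DMSO, 130 °C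
Reagents that add atoms: none
Why: Iodine-catalysed oxidative cyclisation of a 2'-hydroxychalcone in DMSO (oxa-Michael addition, α-iodination, loss of HI, re-oxidation of HI by DMSO) is the standard flavone synthesis and leaves the aryl bromide and the benzyl ethers in place.

Step 4
Reactants: 5 the 3'-bromoflavone
Product: 6 5-(benzyloxy)-2-[4-(benzyloxy)-3-(tributylstannyl)phenyl]-7-methoxy-4H-chromen-4-one
Conditions: (Bu3Sn)2 (1.5 equiv), Pd(PPh3)4 (5 mol %), toluene, 110 °C
Reagents that add atoms: hexabutylditin, CCCC[Sn](CCCC)(CCCC)[Sn](CCCC)(CCCC)CCCC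
Why: Pd(0)-catalysed stannylation of an aryl bromide with a distannane (Stille-type coupling) should replace the C3' bromine by SnBu3 without touching the chromone.

Step 5
Reactants: 6 the 3'-stannylflavone
Product: 8 {2-(benzyloxy)-5-[5-(benzyloxy)-7-methoxy-4-oxo-4H-chromen-2-yl]phenyl}(2,4,6-trimethylphenyl)iodonium trifluoromethanesulfonate, via iodonium tosylate 7 (not isolated)
Conditions: MesI(OAc)2 (1.05 equiv), TsOH·H2O (1.05 equiv), MeCN/CH2Cl2, 0 °C, 30 min; then 6, 0 °C → rt; then wash with sat. aq. NaOTf
Reagents that add atoms: iodomesitylene diacetate, CC(=O)OI(OC(C)=O)c1c(C)cc(C)cc1C; p-toluenesulfonic acid monohydrate (counter-ion of 7 only), Cc1ccc(S(=O)(=O)O)cc1.O; sodium trifluoromethanesulfonate, [Na+].[O-]S(=O)(=O)C(F)(F)F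
Why: ipso-Substitution of the C–Sn bond by a Koser-type λ3-iodane (aryl transfer from tin to iodine(III)) should give the unsymmetrical diaryliodonium salt only at C3', much faster than any attack on the electron-rich ring A, and anion metathesis installs the weakly coordinating triflate.

Step 6
Reactants: 9 1-[2,4-bis(benzyloxy)-6-hydroxyphenyl]ethan-1-one
Product: 10 tert-butyl 3-[2,4-bis(benzyloxy)-6-hydroxyphenyl]-3-oxopropanoate
Conditions: LiHMDS (3.2 equiv), THF, −78 °C; Boc2O (1.1 equiv), −78 → 0 °C; aq. NH4Cl
Reagents that add atoms: di-tert-butyl dicarbonate, CC(C)(C)OC(=O)OC(=O)OC(C)(C)C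
Why: Claisen-type C-acylation of the ketone enolate of the phenoxide–enolate dianion (any O-Boc phenol formed can pass its acyl group to carbon by a Baker–Venkataraman-type shift) should give the β-keto ester, and the tert-butyl ester resists lactonisation to a 4-hydroxycoumarin.

Step 7
Reactants: 10 the tert-butyl β-keto ester; 11 4-(benzyloxy)benzaldehyde
Product: 13 racemic tert-butyl 5,7-bis(benzyloxy)-2-[4-(benzyloxy)phenyl]-4-oxochromane-3-carboxylate (cis and trans keto forms and enol, used as the mixture), via alkylidene β-keto ester 12 (not isolated)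
Conditions: piperidine (20 mol %), AcOH (20 mol %), 4 Å MS, toluene, rt → 50 °C
Reagents that add atoms: none
Why: Knoevenagel condensation followed by amine-mediated 6-endo-trig oxa-Michael addition of the 2'-phenol should close the pyranone ring, and no stereocontrol is needed because all isomers of 13 interconvert in step 8.

Step 8
Reactants: 13 the racemic flavanone β-keto ester (1.3 equiv); 8 the flavone aryl(mesityl)iodonium triflate
Product: 14 tert-butyl (2R,3S)-5,7-bis(benzyloxy)-3-{2-(benzyloxy)-5-[5-(benzyloxy)-7-methoxy-4-oxo-4H-chromen-2-yl]phenyl}-2-[4-(benzyloxy)phenyl]-4-oxochromane-3-carboxylate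
Conditions: (CuOTf)2·PhMe (5 mol %), (S,S)-Ph-BOX (12 mol %), Na2CO3 (1.5 equiv), i-Pr2NEt (20 mol %), 4 Å MS, CH2Cl2, −20 → 0 °C, 8 added slowly
Reagents that add atoms: none
Why: Proposed new method: the amine keeps both enantiomers, both C3 epimers and the enol of 13 in equilibrium through the achiral ring-opened alkylidene 12 (retro-oxa-Michael and 6-endo-trig oxa-Michael re-closure, the only ring-closing event of the step), while the aryl–Cu(III)–bisoxazoline species formed by oxidative addition of Cu(I) to 8 binds the β-keto ester enolate as an O,O-chelate and forms the C3–C3' bond by reductive elimination. The closest known reaction types are the Cu–bisoxazoline-catalysed enantioselective α-arylation of enol silanes with diaryliodonium salts, the base-mediated C-arylation of cyclic β-keto esters with diaryliodonium salts to quaternary centres, and the Cu–bisoxazoline-catalysed enantioselective electrophilic functionalisation of cyclic β-keto esters; a dynamic kinetic version on a flavanone β-keto ester has not been shown. At C3 the aryl group should enter anti to the pseudoaxial C2 aryl group (substrate control, A1,2 strain with the ester) and on the enolate face left open by the ligand. At C2, anti attack on that face is possible only for the (2S) enolate, so the catalyst selects this enantiomer, and the quaternary C3 can no longer enolise, which locks C2 (its descriptor becomes R in 14 only through the change of CIP priorities). The step needs enantiomer selection (ligand), C- over O-arylation (chelated soft enolate, bond formation at carbon on copper), transfer of the flavone aryl and not of mesityl (the 2,6-disubstituted mesityl is the group that stays on iodine under Cu catalysis), and racemisation faster than arylation (slow addition of 8, amine co-catalyst).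

Step 9
Reactants: 14 the arylated tert-butyl ester
Product: 16 (2S,3R)-5,7-bis(benzyloxy)-3-{2-(benzyloxy)-5-[5-(benzyloxy)-7-methoxy-4-oxo-4H-chromen-2-yl]phenyl}-2-[4-(benzyloxy)phenyl]chroman-4-one, via β-keto acid 15 (not isolated)
Conditions: TFA/CH2Cl2 (1:4), 0 °C → rt; then toluene, 60 °C
Reagents that add atoms: none
Why: Acidolysis of the tert-butyl ester (loss of isobutene) and decarboxylation of the β-keto acid through its cyclic transition state give the enol, whose ketonisation and acid-catalysed equilibration should place the C3 aryl trans (diequatorial) to the C2 aryl, setting 3R while C2 is untouched.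

Step 10
Reactants: 16 the pentabenzyl ether
Product: 17 (2S,3R)-5,7-dihydroxy-3-[2-hydroxy-5-(5-hydroxy-7-methoxy-4-oxo-4H-chromen-2-yl)phenyl]-2-(4-hydroxyphenyl)chroman-4-one (target)
Conditions: H2 (1 atm), 10 % Pd/C, EtOAc/MeOH, rt
Reagents that add atoms: none
Why: Pd-catalysed hydrogenolysis of the five aryl benzyl ethers under neutral conditions should be faster than reduction of the flavone C2=C3 bond or cleavage of the cyclic benzylic C2–O1 bond, and the neutral medium preserves C2 and C3.

**Compound list**

1 | 2',6'-dihydroxy-4'-methoxyacetophenone | CC(=O)c1c(O)cc(OC)cc1O | starting material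
2 | 1-[2-(benzyloxy)-6-hydroxy-4-methoxyphenyl]ethan-1-one | CC(=O)c1c(O)cc(OC)cc1OCc1ccccc1 | intermediate
3 | 4-(benzyloxy)-3-bromobenzaldehyde | O=Cc1ccc(OCc2ccccc2)c(Br)c1 | starting material
4 | (E)-1-[2-(benzyloxy)-6-hydroxy-4-methoxyphenyl]-3-[4-(benzyloxy)-3-bromophenyl]prop-2-en-1-one | COc1cc(O)c(C(=O)/C=C/c2ccc(OCc3ccccc3)c(Br)c2)c(OCc2ccccc2)c1 | intermediate
5 | 5-(benzyloxy)-2-[4-(benzyloxy)-3-bromophenyl]-7-methoxy-4H-chromen-4-one | COc1cc(OCc2ccccc2)c2c(=O)cc(-c3ccc(OCc4ccccc4)c(Br)c3)oc2c1 | intermediate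
6 | 5-(benzyloxy)-2-[4-(benzyloxy)-3-(tributylstannyl)phenyl]-7-methoxy-4H-chromen-4-one | COc1cc(OCc2ccccc2)c2c(=O)cc(-c3ccc(OCc4ccccc4)c([Sn](CCCC)(CCCC)CCCC)c3)oc2c1 | intermediate
7 | {2-(benzyloxy)-5-[5-(benzyloxy)-7-methoxy-4-oxo-4H-chromen-2-yl]phenyl}(2,4,6-trimethylphenyl)iodonium p-toluenesulfonate | COc1cc(OCc2ccccc2)c2c(=O)cc(-c3ccc(OCc4ccccc4)c([I+]c4c(C)cc(C)cc4C)c3)oc2c1.Cc1ccc(S(=O)(=O)[O-])cc1 | intermediate
8 | {2-(benzyloxy)-5-[5-(benzyloxy)-7-methoxy-4-oxo-4H-chromen-2-yl]phenyl}(2,4,6-trimethylphenyl)iodonium trifluoromethanesulfonate | COc1cc(OCc2ccccc2)c2c(=O)cc(-c3ccc(OCc4ccccc4)c([I+]c4c(C)cc(C)cc4C)c3)oc2c1.[O-]S(=O)(=O)C(F)(F)F | intermediate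
9 | 1-[2,4-bis(benzyloxy)-6-hydroxyphenyl]ethan-1-one | CC(=O)c1c(O)cc(OCc2ccccc2)cc1OCc1ccccc1 | starting material
10 | tert-butyl 3-[2,4-bis(benzyloxy)-6-hydroxyphenyl]-3-oxopropanoate | CC(C)(C)OC(=O)CC(=O)c1c(O)cc(OCc2ccccc2)cc1OCc1ccccc1 | intermediate
11 | 4-(benzyloxy)benzaldehyde | O=Cc1ccc(OCc2ccccc2)cc1 | starting material
12 | tert-butyl 2-[2,4-bis(benzyloxy)-6-hydroxybenzoyl]-3-[4-(benzyloxy)phenyl]prop-2-enoate (E/Z) | CC(C)(C)OC(=O)C(=Cc1ccc(OCc2ccccc2)cc1)C(=O)c1c(O)cc(OCc2ccccc2)cc1OCc1ccccc1 | intermediate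
13 | racemic tert-butyl 5,7-bis(benzyloxy)-2-[4-(benzyloxy)phenyl]-4-oxochromane-3-carboxylate | CC(C)(C)OC(=O)C1C(=O)c2c(OCc3ccccc3)cc(OCc3ccccc3)cc2OC1c1ccc(OCc2ccccc2)cc1 | intermediate
14 | tert-butyl (2R,3S)-5,7-bis(benzyloxy)-3-{2-(benzyloxy)-5-[5-(benzyloxy)-7-methoxy-4-oxo-4H-chromen-2-yl]phenyl}-2-[4-(benzyloxy)phenyl]-4-oxochromane-3-carboxylate | COc1cc(OCc2ccccc2)c2c(=O)cc(-c3ccc(OCc4ccccc4)c([C@@]4(C(=O)OC(C)(C)C)C(=O)c5c(OCc6ccccc6)cc(OCc6ccccc6)cc5O[C@@H]4c4ccc(OCc5ccccc5)cc4)c3)oc2c1 | intermediate
15 | (2R,3S)-5,7-bis(benzyloxy)-3-{2-(benzyloxy)-5-[5-(benzyloxy)-7-methoxy-4-oxo-4H-chromen-2-yl]phenyl}-2-[4-(benzyloxy)phenyl]-4-oxochromane-3-carboxylic acid | COc1cc(OCc2ccccc2)c2c(=O)cc(-c3ccc(OCc4ccccc4)c([C@@]4(C(=O)O)C(=O)c5c(OCc6ccccc6)cc(OCc6ccccc6)cc5O[C@@H]4c4ccc(OCc5ccccc5)cc4)c3)oc2c1 | intermediate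
16 | (2S,3R)-5,7-bis(benzyloxy)-3-{2-(benzyloxy)-5-[5-(benzyloxy)-7-methoxy-4-oxo-4H-chromen-2-yl]phenyl}-2-[4-(benzyloxy)phenyl]chroman-4-one | COc1cc(OCc2ccccc2)c2c(=O)cc(-c3ccc(OCc4ccccc4)c([C@H]4C(=O)c5c(OCc6ccccc6)cc(OCc6ccccc6)cc5O[C@@H]4c4ccc(OCc5ccccc5)cc4)c3)oc2c1 | intermediate
17 | (2S,3R)-5,7-dihydroxy-3-[2-hydroxy-5-(5-hydroxy-7-methoxy-4-oxo-4H-chromen-2-yl)phenyl]-2-(4-hydroxyphenyl)chroman-4-one | COc1cc(O)c2c(=O)cc(-c3ccc(O)c([C@H]4C(=O)c5c(O)cc(O)cc5O[C@@H]4c4ccc(O)cc4)c3)oc2c1 | target

**Summary**

Total step count: 10. Longest linear sequence: 8 steps (steps 1–5, then 8–10, from compound 1).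

Steps most likely to fail:

1. Step 8 (proposed new method). The aryl transfer to a very congested quaternary centre may be slower than O-arylation of the ring-opened phenol, or the catalyst may discriminate the two interconverting enantiomers poorly, leaving low enantiomeric purity at C2. The fallback uses known chemistry; it sets out from 10, 11 and 6 and comes back at 14. The Knoevenagel condensation of 10 with 11 is stopped at the alkylidene 12 (piperidine/AcOH, benzene, rt), which is isolated. 12 is then cyclised with a cinchona-derived bifunctional thiourea (the pseudoenantiomer that gives the 2S series) in toluene at −25 °C, a catalytic enantioselective intramolecular oxa-Michael addition, to give tert-butyl (2S)-5,7-bis(benzyloxy)-2-[4-(benzyloxy)phenyl]-4-oxochromane-3-carboxylate F1. In parallel, stannane 6 is converted by tin–lead exchange (Pb(OAc)4, cat. Hg(OAc)2, CHCl3) into the aryllead triacetate F2. F2 arylates F1 in CHCl3/pyridine at 40 °C (Pinhey ligand coupling of a β-keto ester) anti to the C2 aryl group to give 14.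

2. Step 10. Saturation of the flavone C2=C3 bond or hydrogenolytic opening of the flavanone at the benzylic C2–O1 bond may compete before all five ethers are cleaved. The fallback sets out from 16 and comes back at 17: Lewis-acid debenzylation with BCl3 and pentamethylbenzene as cation scavenger in CH2Cl2 at −78 °C. The unchelated 7-methoxy group should survive, and no new compound is made (F0).

3. Step 6. O-Acylation of the phenoxide or enolate and double acylation may compete with C-acylation of the dianion. The fallback sets out from 9 and comes back at 10: chemoselective O-acylation (Boc2O, cat. DMAP, Et3N, CH2Cl2) gives 2-acetyl-3,5-bis(benzyloxy)phenyl tert-butyl carbonate F3. Treatment with LiHMDS (2.2 equiv) in THF at −78 → 0 °C then moves the alkoxycarbonyl group from oxygen to the enolate carbon (Baker–Venkataraman-type transfer) to give 10.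

**Further compounds**

F1 | step 8 | tert-butyl (2S)-5,7-bis(benzyloxy)-2-[4-(benzyloxy)phenyl]-4-oxochromane-3-carboxylate (C3 epimers and enol) | CC(C)(C)OC(=O)C1C(=O)c2c(OCc3ccccc3)cc(OCc3ccccc3)cc2O[C@@H]1c1ccc(OCc2ccccc2)cc1
F2 | step 8 | {2-(benzyloxy)-5-[5-(benzyloxy)-7-methoxy-4-oxo-4H-chromen-2-yl]phenyl}lead triacetate | COc1cc(OCc2ccccc2)c2c(=O)cc(-c3ccc(OCc4ccccc4)c([Pb](OC(C)=O)(OC(C)=O)OC(C)=O)c3)oc2c1
F0 | step 10 | none | none
F3 | step 6 | 2-acetyl-3,5-bis(benzyloxy)phenyl tert-butyl carbonate | CC(=O)c1c(OC(=O)OC(C)(C)C)cc(OCc2ccccc2)cc1OCc1ccccc1
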